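**Retrosynthetic overview**
1. Last bond C8–C9 (bisabolane numbering): catalyst-controlled, (S)-selective allylboration of 3-methylbut-2-enal by a ring-bearing 2-substituted allylboronate.
2. Ring C6–OH next to the C7=C14 methylene: SeO2 ene/[2,3] oxygenation of the C6–H isopropenyl-type precursor, with the face fixed by the axial C2 chlorine.
3. C3–Br/C2–Cl: trans-diaxial chlorohydrin of the ring alkene, then OH → Br with retention; both centres are set by the C6–H stereocentre, which line 2 then erases and rebuilds.
4. Allylic chloride handle at C8: metalation and chlorination of the isopropenyl methyl of limonene.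
5. The single ring is formed first, as in the biosynthesis (linalyl/nerolidyl → terpinyl/bisabolyl cation, C1–C6 bond), from (R)-linalool phosphate with C3 → C6 chirality transfer; the C5 unit joins the C10 ring at the end.

Locants in the overview are bisabolane numbers (ring C1–C6, methyl C15 on C3, side chain from C7 on C6, C14 the methylene); names in the steps use IUPAC locants.

Assumption: chirality transfer in step 1 is taken as incomplete (limonene of about 75–85% ee); the antipodal ring series is carried along and leaves after step 7 as the diastereomer with the unlike ring/carbinol pairing, removed by chromatography, so the target is isolated enantiopure.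

**Route**

Step 1
Reactants: 1 (R)-linalool [(3R)-3,7-dimethylocta-1,6-dien-3-ol]
Product: 3 (R)-limonene [(4R)-1-methyl-4-(prop-1-en-2-yl)cyclohex-1-ene], via linalyl diethyl phosphate 2 (not isolated)
Conditions: n-BuLi, toluene, −78 °C; ClP(O)(OEt)2, −78 → −30 °C; MeAl(OC6H2-2,6-tBu2-4-Me)2 (2 equiv), −78 → −20 °C
Reagents that add atoms: none
Why: Proposed new method: the bulky aluminium Lewis acid ionises the tertiary allylic phosphate to a cisoid linalyl cation–phosphatoaluminate ion pair, the C6=C7 bond captures C1 anti to the departing phosphate (anti-SN2', endo chain fold; cation–olefin cyclization to the α-terpinyl cation, the monoterpene counterpart of the nerolidyl → bisabolyl closure), so the C3 configuration is relayed to the new ring stereocentre as (R), and the hindered counter-ion removes a methyl proton to give the isopropenyl group; the closest known reactions are the aluminium-aryloxide-promoted cyclization of neryl diethyl phosphate to limonene and the solvolytic linalyl → α-terpinyl cyclization, which keeps part of the C3 chirality in this sense.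

Step 2
Reactants: 3 (R)-limonene
Product: 5 (4R)-4-(3-chloroprop-1-en-2-yl)-1-methylcyclohex-1-ene, via 10-lithiolimonene 4 (not isolated)
Conditions: n-BuLi, TMEDA, hexane, 25 °C, 16 h; C2Cl6, THF, −78 °C
Reagents that add atoms: hexachloroethane, ClC(Cl)(Cl)C(Cl)(Cl)Cl
Why: Allylic lithiation of limonene by n-BuLi·TMEDA takes place at the isopropenyl methyl group (the 2-substituted allyl anion is symmetrical, so one constitution results), and chlorophilic attack of the allyllithium on C2Cl6 (electrophilic chlorination) gives the allylic chloride without touching the ring stereocentre.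

Step 3
Reactants: 5 (4R)-4-(3-chloroprop-1-en-2-yl)-1-methylcyclohex-1-ene
Product: 6 (1S,2S,4R)-2-chloro-4-(3-chloroprop-1-en-2-yl)-1-methylcyclohexan-1-ol
Conditions: trichloroisocyanuric acid (0.37 equiv), acetone/H2O 5:1, 0 °C
Reagents that add atoms: trichloroisocyanuric acid, O=C1N(Cl)C(=O)N(Cl)C(=O)N1Cl; water, O
Why: Chlorohydrin formation (HOCl addition): the chloronium ion forms on the trisubstituted ring alkene (the side-chain alkene is only 1,1-disubstituted and deactivated by its allylic chlorine) and water opens it in the Markovnikov, trans-diaxial sense, which in the half-chair with the C4 substituent equatorial requires Cl+ on the face trans to that substituent and so sets C2 (S) and C1 (S) from C4 (R), the course known for the limonene bromohydrin.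

Step 4
Reactants: 6 (1S,2S,4R)-2-chloro-4-(3-chloroprop-1-en-2-yl)-1-methylcyclohexan-1-ol
Product: 7 (1S,2S,4R)-1-bromo-2-chloro-4-(3-chloroprop-1-en-2-yl)-1-methylcyclohexane
Conditions: Me3SiBr (2 equiv), CH2Cl2, −20 → 0 °C
Reagents that add atoms: bromotrimethylsilane, C[Si](C)(C)Br
Why: SN1 substitution of the tertiary alcohol with neighbouring-group participation: the axial C–Cl bond anti-periplanar to the leaving oxygen bridges to a chloronium ion, which bromide opens at the tertiary carbon from the face the oxygen left, giving the trans-diaxial tertiary bromide/secondary chloride with retention at C1, while the 2-(chloromethyl)allyl alkene is too electron-poor to be hydrobrominated under these conditions.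

Step 5
Reactants: 7 (1S,2S,4R)-1-bromo-2-chloro-4-(3-chloroprop-1-en-2-yl)-1-methylcyclohexane
Product: 10 (1R,3S,4S)-4-bromo-3-chloro-1-(3-chloroprop-1-en-2-yl)-4-methylcyclohexan-1-ol, via allylseleninic acid 8 (not isolated), via selenoxylate ester 9 (not isolated)
Conditions: SeO2 (0.5 equiv), t-BuOOH (3 equiv), salicylic acid (0.1 equiv), CH2Cl2, 25 °C
Reagents that add atoms: selenium dioxide, O=[Se]=O; tert-butyl hydroperoxide, CC(C)(C)OO
Why: SeO2 allylic hydroxylation (ene reaction then [2,3]-sigmatropic shift, the chemistry that turns limonene into p-mentha-1,8-dien-4-ol): Se=O adds to the =CH2 terminus with transfer of the ring methine hydrogen (the CH2Cl hydrogens are deactivated), and the allylseleninic acid returns oxygen to the now trigonal ring carbon from the equatorial direction, anti to the 1,3-related axial chlorine, so the erased C–H stereocentre is rebuilt as the (1R) carbinol cis to bromine and trans to chlorine.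

Step 6
Reactants: 10 (1R,3S,4S)-4-bromo-3-chloro-1-(3-chloroprop-1-en-2-yl)-4-methylcyclohexan-1-ol
Product: 11 (1R,3S,4S)-4-bromo-3-chloro-4-methyl-1-[3-(4,4,5,5-tetramethyl-1,3,2-dioxaborolan-2-yl)prop-1-en-2-yl]cyclohexan-1-ol
Conditions: Pd2(dba)3 [tris(dibenzylideneacetone)dipalladium] (2.5 mol %), B2pin2 (1.2 equiv), KOAc (1.5 equiv), THF, 45 °C
Reagents that add atoms: bis(pinacolato)diboron, CC1(C)OB(OC1(C)C)B1OC(C)(C)C(C)(C)O1
Why: Miyaura-type allylic borylation: zerovalent palladium inserts into the allylic C–Cl bond (far faster than into the tertiary C–Br or secondary C–Cl bond), acetate-assisted transmetallation with B2pin2 and reductive elimination give the allylboronate, the 2-substituted π-allyl being symmetrical and no stereocentre being involved.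

Step 7
Reactants: 11 (1R,3S,4S)-4-bromo-3-chloro-4-methyl-1-[3-(4,4,5,5-tetramethyl-1,3,2-dioxaborolan-2-yl)prop-1-en-2-yl]cyclohexan-1-ol; 12 3-methylbut-2-enal
Product: 14 (1R,3S,4S)-4-bromo-3-chloro-1-[(4S)-4-hydroxy-6-methylhepta-1,5-dien-2-yl]-4-methylcyclohexan-1-ol (CNP0365435.1), via pinacol borate ester 13 (not isolated)
Conditions: (S)-3,3'-bis(2,4,6-triisopropylphenyl)-1,1'-binaphthyl-2,2'-diyl hydrogen phosphate (5 mol %), 4 Å molecular sieves, toluene, −30 °C; aq. NaHCO3
Reagents that add atoms: none
Why: Chiral-phosphoric-acid-catalysed allylboration through a closed six-membered chair transition state: the (S)-acid, antipode of the one that gives (R)-carbinols from aryl and alkenyl aldehydes, sends the allyl group to the si face of the enal and sets the carbinol as (S) under catalyst control, the distant ring stereocentres having little say, and the borate ester is hydrolysed on work-up.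

**Compound list**
1 | (3R)-3,7-dimethylocta-1,6-dien-3-ol [(R)-linalool] | C=C[C@](C)(O)CCC=C(C)C | starting material
2 | diethyl (3R)-3,7-dimethylocta-1,6-dien-3-yl phosphate | C=C[C@](C)(OP(=O)(OCC)OCC)CCC=C(C)C | intermediate
3 | (4R)-1-methyl-4-(prop-1-en-2-yl)cyclohex-1-ene [(R)-limonene] | C=C(C)[C@@H]1CCC(C)=CC1 | intermediate
4 | {2-[(1R)-4-methylcyclohex-3-en-1-yl]prop-2-en-1-yl}lithium | [Li]CC(=C)[C@@H]1CCC(C)=CC1 | intermediate
5 | (4R)-4-(3-chloroprop-1-en-2-yl)-1-methylcyclohex-1-ene | ClCC(=C)[C@@H]1CCC(C)=CC1 | intermediate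
6 | (1S,2S,4R)-2-chloro-4-(3-chloroprop-1-en-2-yl)-1-methylcyclohexan-1-ol | ClCC(=C)[C@@H]1CC[C@](C)(O)[C@@H](Cl)C1 | intermediate
7 | (1S,2S,4R)-1-bromo-2-chloro-4-(3-chloroprop-1-en-2-yl)-1-methylcyclohexane | ClCC(=C)[C@@H]1CC[C@](C)(Br)[C@@H](Cl)C1 | intermediate
8 | 3-chloro-2-[(3S,4S)-4-bromo-3-chloro-4-methylcyclohexylidene]propane-1-seleninic acid (alkene geometry not fixed by the route) | O[Se](=O)CC(CCl)=C1CC[C@](C)(Br)[C@@H](Cl)C1 | intermediate
9 | (1R,3S,4S)-4-bromo-3-chloro-1-(3-chloroprop-1-en-2-yl)-4-methylcyclohexyl hydrogen selenoxylate (RO–Se–OH, divalent selenium) | O[Se]O[C@]1(C(=C)CCl)CC[C@](C)(Br)[C@@H](Cl)C1 | intermediate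
10 | (1R,3S,4S)-4-bromo-3-chloro-1-(3-chloroprop-1-en-2-yl)-4-methylcyclohexan-1-ol | ClCC(=C)[C@@]1(O)CC[C@](C)(Br)[C@@H](Cl)C1 | intermediate
11 | (1R,3S,4S)-4-bromo-3-chloro-4-methyl-1-[3-(4,4,5,5-tetramethyl-1,3,2-dioxaborolan-2-yl)prop-1-en-2-yl]cyclohexan-1-ol | CC1(C)OB(CC(=C)[C@@]2(O)CC[C@](C)(Br)[C@@H](Cl)C2)OC1(C)C | intermediate
12 | 3-methylbut-2-enal | CC(C)=CC=O | starting material
13 | 2-{[(4S)-2-[(1R,3S,4S)-4-bromo-3-chloro-1-hydroxy-4-methylcyclohexyl]-6-methylhepta-1,5-dien-4-yl]oxy}-4,4,5,5-tetramethyl-1,3,2-dioxaborolane | C=C(C[C@H](OB1OC(C)(C)C(C)(C)O1)C=C(C)C)[C@@]1(O)CC[C@](C)(Br)[C@@H](Cl)C1 | intermediate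
14 | (1R,3S,4S)-4-bromo-3-chloro-1-[(4S)-4-hydroxy-6-methylhepta-1,5-dien-2-yl]-4-methylcyclohexan-1-ol | C=C(C[C@H](O)C=C(C)C)[C@@]1(O)CC[C@](C)(Br)[C@@H](Cl)C1 | target

**Step count and risks**
Total steps: 7. Longest linear sequence: 7 (1 → 14); 12 is bought.

Steps most likely to fail:

Step 1. The transoid cation gives acyclic trienes, some terpinolene-type alkene can form, and the chirality transfer may be only partial. The fallback sets out from 1 and comes back at 3. Compound 1 is acylated (n-BuLi, then 4-nitrobenzoyl chloride, THF, −78 → 0 °C) to (3R)-3,7-dimethylocta-1,6-dien-3-yl 4-nitrobenzoate F1. Solvolysis of this ester in buffered aqueous acetone (2,6-lutidine, 60 °C) runs the same cation–olefin closure but ends by water capture, giving 2-[(1R)-4-methylcyclohex-3-en-1-yl]propan-2-ol F2 ((R)-α-terpineol) with the C3 → ring chirality transfer known for this solvolysis. Dehydration with POCl3/pyridine at 0 °C, which takes a methyl hydrogen, then returns 3.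

Step 4. The β-chloro tertiary cation ionises slowly, so E1 loss, Cl/Br exchange at the allylic CH2Cl or hydrobromination of the side-chain alkene could intervene. The fallback sets out from 5 and comes back at 7. Anti-dichlorination of the ring alkene with Et4NCl3 (CH2Cl2, −78 °C) gives (1S,2S,4R)-1,2-dichloro-4-(3-chloroprop-1-en-2-yl)-1-methylcyclohexane F3; both trans-diaxial opening modes lead to this one diastereomer because the two halogens are the same. Exchange of the tertiary chlorine alone with BBr3 (0.4 equiv, CH2Cl2, −78 °C), through the same chloronium ion, then gives 7.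

Step 5. The ene reaction on an alkene deactivated by the allylic chlorine may be slow, and the equatorial delivery of oxygen rests on a conformational argument and not on a precedent for this ring. The fallback sets out from 7 and comes back at 10. PdCl2(MeCN)2 (5 mol %, CH2Cl2, 25 °C; divalent palladium does not insert into the allylic chloride) isomerises the 1,1-disubstituted alkene to the more stable tetrasubstituted alkylidene (1S,2S)-1-bromo-2-chloro-4-(1-chloropropan-2-ylidene)-1-methylcyclohexane F4. A Schenck ene reaction with singlet oxygen (O2, 5,10,15,20-tetraphenylporphyrin, visible light, CH2Cl2, 0 °C) takes a methyl hydrogen and puts oxygen on the ring carbon, again equatorially and anti to the axial chlorine, to give (1R,3S,4S)-4-bromo-3-chloro-1-(3-chloroprop-1-en-2-yl)-4-methylcyclohexyl hydroperoxide F5. PPh3 reduces this to 10.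

**Further compounds**
F1 | step 1 | (3R)-3,7-dimethylocta-1,6-dien-3-yl 4-nitrobenzoate | C=C[C@](C)(OC(=O)c1ccc(cc1)[N+](=O)[O-])CCC=C(C)C
F2 | step 1 | 2-[(1R)-4-methylcyclohex-3-en-1-yl]propan-2-ol | CC(C)(O)[C@@H]1CCC(C)=CC1
F3 | step 4 | (1S,2S,4R)-1,2-dichloro-4-(3-chloroprop-1-en-2-yl)-1-methylcyclohexane | ClCC(=C)[C@@H]1CC[C@](C)(Cl)[C@@H](Cl)C1
F4 | step 5 | (1S,2S)-1-bromo-2-chloro-4-(1-chloropropan-2-ylidene)-1-methylcyclohexane (alkene geometry not fixed) | ClCC(C)=C1CC[C@](C)(Br)[C@@H](Cl)C1
F5 | step 5 | (1R,3S,4S)-4-bromo-3-chloro-1-(3-chloroprop-1-en-2-yl)-4-methylcyclohexyl hydroperoxide | OO[C@]1(C(=C)CCl)CC[C@](C)(Br)[C@@H](Cl)C1
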